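Target 34 ← ester hydrolysis and one diimide treatment of tetraene 32 ← Wittig union of cyclohexadienylmethyl phosphonium salt 8 with epoxy aldehyde 30; the ring–CH2CH2–oxirane link is first made as CH=CH.
8 ← enol triflate and Stille homologation of 2,2,6-trimethylcyclohex-3-enone 4 ← ring-closing metathesis of acyclic dienone 3 (2-methylpent-4-enal + prenyl Grignard). With the ring numbered as 2,6,6-trimethylcyclohex-1-enyl (C1 carries the side chain, C6 the two methyls), this closes the carbocycle at C4–C5, first as C4=C5.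
Enabling feature: the quaternary C6 (gem-dimethyl) next to C5, and the sp2 ring carbon C1 (a ketone in 3) between the two alkene-bearing carbons. They fold the 1,6-diene for closure, and C6, having no hydrogen, keeps the new C4=C5 alkene from migrating or aromatising, so it can be carried to the end and removed together with the two olefination alkenes.
30 ← Sharpless epoxidation of a dienol ← vinylogous Horner–Wadsworth–Emmons reaction of phosphonate 12 with dioxane aldehyde 24 ← 1,2-dioxane 21 ← invertive perhydrolysis of (R)-epoxide 19 (from (S)-2-methylglycidol 13) and 6-exo SN2 closure onto a mesylate whose two centres come from an (E)-crotylboration.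
Order of ring formation: cyclohexene carbocycle (step 3), 1,2-dioxane (step 15), oxirane (step 21).

Key step: step 3

Assumption: 1, 9, 10, 13, the two Grignard solutions and (tributylstannyl)methanol are taken as bought, and the tartrate crotylboronate of step 12 is used as the known stock reagent made in one pot from (E)-but-2-ene, n-BuLi/KOt-Bu, B(Oi-Pr)3 and (R,R)-diisopropyl tartrate.

Step 1
Reactants: 1 2-methylpent-4-enal (racemic)
Product: 2 3,3,5-trimethylocta-1,7-dien-4-ol
Conditions: Me2C=CHCH2MgCl, THF, −78 to 0 °C; then H2O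
Reagents that add atoms: prenylmagnesium chloride, CC(C)=CC[Mg]Cl
Why: Allylic Grignard addition to an aldehyde runs through a six-membered SE2' transition state and bonds the more substituted γ-carbon, which creates the quaternary gem-dimethyl carbon with its vinyl group attached; the carbinol and α-methyl centres form without control, which is harmless because both are flattened in steps 2 and 4.

Step 2
Reactants: 2 3,3,5-trimethylocta-1,7-dien-4-ol
Product: 3 3,3,5-trimethylocta-1,7-dien-4-one
Conditions: Dess–Martin periodinane, CH2Cl2, rt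
Reagents that add atoms: none
Why: Dess–Martin oxidation converts the hindered secondary alcohol into the ketone under neutral conditions that leave both terminal alkenes in place and form no stereocentre.

Step 3
Reactants: 3 3,3,5-trimethylocta-1,7-dien-4-one
Product: 4 2,2,6-trimethylcyclohex-3-en-1-one
Conditions: second-generation Grubbs catalyst (2 mol%), CH2Cl2 (0.02 M), 40 °C
Reagents that add atoms: none
Why: The ruthenium alkylidene loads onto the unhindered allyl terminus of 3, adds [2+2] to the vinyl group on the quaternary carbon, and the ruthenacyclobutane collapses with loss of ethene, so that the two inner alkene carbons become the C3=C4 bond of 4, the later C4–C5 bond of the target ring. The closest known reaction type is ring-closing metathesis of 1,6-dienes with an allylic quaternary centre to give cyclohexenes. One ring is closed, the six-membered carbocycle, by C=C bond formation between the inner carbons of the two terminal alkenes of a seven-atom diene chain. No stereocentre is created, and the one already present (the methyl-bearing α-carbon) is racemic and is flattened in step 4. The step needs cyclisation to outrun acyclic diene metathesis and the new alkene to stay where it forms: the gem-dimethyl group and the carbonyl between the two arms fold the chain (gem-dialkyl effect), dilution does the rest, and the fully substituted carbon blocks migration of the alkene into conjugation with the ketone on that side.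

Step 4
Reactants: 4 2,2,6-trimethylcyclohex-3-en-1-one
Product: 6 2,6,6-trimethylcyclohexa-1,4-dien-1-yl trifluoromethanesulfonate, via potassium dienolate 5 (not isolated)
Conditions: KN(SiMe3)2, THF, −78 °C; then PhNTf2, −78 to 0 °C
Reagents that add atoms: N-phenyl-bis(trifluoromethanesulfonimide), O=S(=O)(N(c1ccccc1)S(=O)(=O)C(F)(F)F)C(F)(F)F
Why: Enol triflate formation: the only α-hydrogen of 4 sits on the methyl-bearing carbon (the other α-carbon is quaternary), so deprotonation can give a single dienolate, whose O-triflation fixes the position of the future tetrasubstituted ring alkene and removes the racemic stereocentre.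

Step 5
Reactants: 6 2,6,6-trimethylcyclohexa-1,4-dien-1-yl trifluoromethanesulfonate
Product: 7 (2,6,6-trimethylcyclohexa-1,4-dien-1-yl)methanol
Conditions: Bu3SnCH2OH, Pd(PPh3)4 (5 mol%), LiCl, 1,4-dioxane, 95 °C
Reagents that add atoms: (tributylstannyl)methanol, OC[Sn](CCCC)(CCCC)CCCC
Why: Stille cross-coupling of the enol triflate (oxidative addition to zerovalent palladium, chloride-assisted transmetalation, reductive elimination) transfers the hydroxymethyl group of the stannane to the ring carbon with the alkene position retained; no stereocentre is formed.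

Step 6
Reactants: 7 (2,6,6-trimethylcyclohexa-1,4-dien-1-yl)methanol
Product: 8 [(2,6,6-trimethylcyclohexa-1,4-dien-1-yl)methyl]triphenylphosphonium bromide
Conditions: Ph3P·HBr, MeOH, rt
Reagents that add atoms: triphenylphosphine hydrobromide, c1ccc(cc1)[PH+](c1ccccc1)c1ccccc1.[Br-]
Why: Phosphonium salt formation from an allylic alcohol with triphenylphosphine hydrobromide (ionisation to the allylic cation–bromide pair and capture by the phosphine at the unhindered primary terminus) is the usual entry to cyclogeranyl-type Wittig salts.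

Step 7
Reactants: 9 ethyl 2-(triphenyl-λ5-phosphanylidene)propanoate; 10 chloroacetaldehyde
Product: 11 ethyl (2E)-4-chloro-2-methylbut-2-enoate
Conditions: CH2Cl2, 0 °C to rt (10 as its aqueous solution)
Reagents that add atoms: none
Why: Wittig olefination with a stabilised α-methyl ylide gives the (E)-trisubstituted enoate under thermodynamic control of the oxaphosphetane, which fixes the E geometry of the alkene that later becomes the oxirane.

Step 8
Reactants: 11 ethyl (2E)-4-chloro-2-methylbut-2-enoate
Product: 12 ethyl (2E)-4-(diethoxyphosphoryl)-2-methylbut-2-enoate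
Conditions: P(OEt)3 (neat), 130 °C
Reagents that add atoms: triethyl phosphite, CCOP(OCC)OCC
Why: Michaelis–Arbuzov reaction of the primary allylic chloride with triethyl phosphite gives the vinylogous phosphonoacetate with the (E)-enoate unchanged.

Step 9
Reactants: 13 [(2S)-2-methyloxiran-2-yl]methanol
Product: 14 (2R)-2-methylhex-5-ene-1,2-diol
Conditions: CH2=CHCH2MgCl (2.5 equiv), CuI (10 mol%), THF, −30 to 0 °C; then H2O
Reagents that add atoms: allylmagnesium chloride, C=CC[Mg]Cl
Why: Copper-catalysed Grignard opening of the epoxide occurs at its unsubstituted CH2 carbon, so no bond to the bought tertiary C–O stereocentre is touched (the descriptor changes from S to R only through the priority rules).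

Step 10
Reactants: 14 (2R)-2-methylhex-5-ene-1,2-diol
Product: 16 (2R)-2-(but-3-en-1-yl)-2-methyloxirane, via primary monotosylate 15 (not isolated)
Conditions: NaH (2.2 equiv), THF, 0 °C; then 1-(p-tolylsulfonyl)imidazole, 0 °C to rt
Reagents that add atoms: none
Why: Selective sulfonylation of the primary alkoxide and intramolecular Williamson closure (3-exo-tet) by the tertiary alkoxide rebuild an epoxide on the other CH2 group without breaking a bond at the stereocentre, so 16 is the (R)-epoxide.

Step 11
Reactants: 16 (2R)-2-(but-3-en-1-yl)-2-methyloxirane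
Product: 17 3-[(2R)-2-methyloxiran-2-yl]propanal
Conditions: O3, CH2Cl2, −78 °C; then PPh3, −78 °C to rt
Reagents that add atoms: ozone, [O-][O+]=O
Why: Ozonolysis with reductive work-up cleaves the only alkene to the aldehyde, and the epoxide does not react with ozone or with triphenylphosphine at low temperature.

Step 12
Reactants: 17 3-[(2R)-2-methyloxiran-2-yl]propanal
Product: 18 (3R,4S)-4-methyl-1-[(2R)-2-methyloxiran-2-yl]hex-5-en-3-ol
Conditions: (R,R)-tartrate (E)-crotylboronate, toluene, 4 Å molecular sieves, −78 °C; then H2O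
Reagents that add atoms: diisopropyl (4R,5R)-2-[(2E)-but-2-en-1-yl]-1,3,2-dioxaborolane-4,5-dicarboxylate, C/C=C/CB1O[C@H]([C@@H](O1)C(=O)OC(C)C)C(=O)OC(C)C
Why: Tartrate-controlled (E)-crotylboration through a closed chair transition state: the E geometry of the reagent gives the anti relationship of hydroxyl and methyl, and the (R,R)-tartrate directs attack to the si face of the aldehyde, which sets the (3R,4S) configuration under reagent control independent of the remote epoxide centre.

Step 13
Reactants: 18 (3R,4S)-4-methyl-1-[(2R)-2-methyloxiran-2-yl]hex-5-en-3-ol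
Product: 19 (3R,4S)-4-methyl-1-[(2R)-2-methyloxiran-2-yl]hex-5-en-3-yl methanesulfonate
Conditions: MsCl, Et3N, CH2Cl2, 0 °C
Reagents that add atoms: methanesulfonyl chloride, CS(=O)(=O)Cl
Why: Mesylation at oxygen activates the secondary carbinol with retention of configuration and leaves the epoxide untouched under cold, basic conditions.

Step 14
Reactants: 19 (3R,4S)-4-methyl-1-[(2R)-2-methyloxiran-2-yl]hex-5-en-3-yl methanesulfonate
Product: 20 (2S,5R,6S)-2-hydroperoxy-1-hydroxy-2,6-dimethyloct-7-en-5-yl methanesulfonate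
Conditions: H2O2 (anhydrous, in Et2O), H3PMo12O40 (5 mol%), Et2O, rt
Reagents that add atoms: hydrogen peroxide, OO
Why: Heteropolyacid-catalysed perhydrolysis of a 2,2-disubstituted epoxide: H2O2 opens the activated oxirane at the tertiary carbon from the rear (borderline SN2), which inverts the bought stereocentre and gives the (S)-tertiary hydroperoxide, while the mesylate and the terminal alkene are inert to neutral H2O2.

Step 15
Reactants: 20 (2S,5R,6S)-2-hydroperoxy-1-hydroxy-2,6-dimethyloct-7-en-5-yl methanesulfonate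
Product: 21 [(3S,6S)-6-[(2S)-but-3-en-2-yl]-3-methyl-1,2-dioxan-3-yl]methanol
Conditions: Cs2CO3 (1.1 equiv), DMF, 0 °C to rt
Reagents that add atoms: none
Why: Intramolecular O-alkylation of a hydroperoxide (6-exo-tet SN2): the carbonate deprotonates only the hydroperoxide, which is far more acidic than the alcohol, and the peroxide anion displaces the secondary mesylate with inversion, turning the (R)-carbinol carbon of step 12 into the (S)-configured C–O–O carbon of the target.

Step 16
Reactants: 21 [(3S,6S)-6-[(2S)-but-3-en-2-yl]-3-methyl-1,2-dioxan-3-yl]methanol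
Product: 23 (2R)-2-[(3S,6S)-6-(hydroxymethyl)-6-methyl-1,2-dioxan-3-yl]propanoic acid, via dioxanyl propanal 22 (not isolated)
Conditions: O3, acetone/H2O (19:1), 0 °C; then NaClO2, NaH2PO4, 2-methylbut-2-ene, t-BuOH/H2O, 0 °C to rt
Reagents that add atoms: ozone, [O-][O+]=O; sodium chlorite, [Na+].[O-]Cl=O
Why: Ozonolysis in aqueous acetone gives the aldehyde directly and Pinnick oxidation in the same flask converts it to the acid before the α-stereocentre can epimerise or the β-peroxy aldehyde can eliminate, while the dialkyl peroxide and the primary alcohol are inert to both oxidants.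

Step 17
Reactants: 23 (2R)-2-[(3S,6S)-6-(hydroxymethyl)-6-methyl-1,2-dioxan-3-yl]propanoic acid
Product: 24 (2R)-2-[(3S,6S)-6-formyl-6-methyl-1,2-dioxan-3-yl]propanoic acid
Conditions: Dess–Martin periodinane, CH2Cl2, rt
Reagents that add atoms: none
Why: Dess–Martin oxidation of the neopentyl-type primary alcohol gives an α-peroxy aldehyde whose α-carbon is quaternary and therefore cannot enolise.

Step 18
Reactants: 24 (2R)-2-[(3S,6S)-6-formyl-6-methyl-1,2-dioxan-3-yl]propanoic acid; 12 ethyl (2E)-4-(diethoxyphosphoryl)-2-methylbut-2-enoate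
Product: 26 (2R)-2-[(3S,6S)-6-[(1E,3E)-5-ethoxy-4-methyl-5-oxopenta-1,3-dien-1-yl]-6-methyl-1,2-dioxan-3-yl]propanoic acid, via lithiated phosphonate 25 (not isolated)
Conditions: LiN(SiMe3)2 (2.1 equiv), THF, −78 to 0 °C; then aq. H3PO4 (pH 4)
Reagents that add atoms: none
Why: Vinylogous Horner–Wadsworth–Emmons olefination gives the (1E,3E)-dienoate (the 3E geometry comes from 12 and the new alkene is saturated later anyway), and the acid travels as its lithium carboxylate, which cannot form an enolate and so cannot open the β-peroxy acid by elimination.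

Step 19
Reactants: 26 (2R)-2-[(3S,6S)-6-[(1E,3E)-5-ethoxy-4-methyl-5-oxopenta-1,3-dien-1-yl]-6-methyl-1,2-dioxan-3-yl]propanoic acid
Product: 27 (2R)-2-[(3S,6S)-6-[(1E,3E)-5-hydroxy-4-methylpenta-1,3-dien-1-yl]-6-methyl-1,2-dioxan-3-yl]propanoic acid
Conditions: i-Bu2AlH (4.5 equiv), CH2Cl2, −78 °C; then H2O
Reagents that add atoms: none
Why: Low-temperature aluminium hydride 1,2-reduction converts the conjugated ester into the allylic alcohol, while the aluminium carboxylate formed from the free acid is not reduced at −78 °C and dialkyl peroxides should survive i-Bu2AlH at this temperature.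

Step 20
Reactants: 27 (2R)-2-[(3S,6S)-6-[(1E,3E)-5-hydroxy-4-methylpenta-1,3-dien-1-yl]-6-methyl-1,2-dioxan-3-yl]propanoic acid
Product: 28 methyl (2R)-2-[(3S,6S)-6-[(1E,3E)-5-hydroxy-4-methylpenta-1,3-dien-1-yl]-6-methyl-1,2-dioxan-3-yl]propanoate
Conditions: Me3SiCHN2, MeOH/toluene, 0 °C
Reagents that add atoms: (trimethylsilyl)diazomethane, C[Si](C)(C)C=[N+]=[N-]
Why: O-Methylation with (trimethylsilyl)diazomethane in methanol is chemoselective for the carboxylic acid over the alcohol and gives the ester needed because a free acid would interfere with the titanium catalyst of step 21.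

Step 21
Reactants: 28 methyl (2R)-2-[(3S,6S)-6-[(1E,3E)-5-hydroxy-4-methylpenta-1,3-dien-1-yl]-6-methyl-1,2-dioxan-3-yl]propanoate
Product: 29 methyl (2R)-2-[(3S,6S)-6-[(E)-2-[(2S,3S)-3-(hydroxymethyl)-3-methyloxiran-2-yl]ethenyl]-6-methyl-1,2-dioxan-3-yl]propanoate
Conditions: t-BuOOH, Ti(Oi-Pr)4 (10 mol%), L-(+)-diethyl tartrate (12 mol%), 4 Å molecular sieves, CH2Cl2, −20 °C
Reagents that add atoms: tert-butyl hydroperoxide, CC(C)(C)OO
Why: Sharpless asymmetric epoxidation: the titanium tartrate binds the allylic alcohol and delivers oxygen only to the allylic trisubstituted alkene, and L-(+)-diethyl tartrate gives the (2S,3S)-epoxy alcohol from this (E)-2-methyl allylic alcohol under reagent control, independent of the distant dioxane centres.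

Step 22
Reactants: 29 methyl (2R)-2-[(3S,6S)-6-[(E)-2-[(2S,3S)-3-(hydroxymethyl)-3-methyloxiran-2-yl]ethenyl]-6-methyl-1,2-dioxan-3-yl]propanoate
Product: 30 methyl (2R)-2-[(3S,6S)-6-[(E)-2-[(2S,3R)-3-formyl-3-methyloxiran-2-yl]ethenyl]-6-methyl-1,2-dioxan-3-yl]propanoate
Conditions: Dess–Martin periodinane, NaHCO3, CH2Cl2, 0 °C to rt
Reagents that add atoms: none
Why: Buffered Dess–Martin oxidation gives the epoxy aldehyde, whose α-carbon is quaternary so that the oxirane centres cannot epimerise (the descriptor of that carbon changes to R only through the priority rules).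

Step 23
Reactants: 8 [(2,6,6-trimethylcyclohexa-1,4-dien-1-yl)methyl]triphenylphosphonium bromide; 30 methyl (2R)-2-[(3S,6S)-6-[(E)-2-[(2S,3R)-3-formyl-3-methyloxiran-2-yl]ethenyl]-6-methyl-1,2-dioxan-3-yl]propanoate
Product: 32 methyl (2R)-2-[(3S,6S)-6-methyl-6-[(E)-2-[(2S,3S)-3-methyl-3-[2-(2,6,6-trimethylcyclohexa-1,4-dien-1-yl)ethenyl]oxiran-2-yl]ethenyl]-1,2-dioxan-3-yl]propanoate, via phosphonium ylide 31 (not isolated)
Conditions: 8, NaN(SiMe3)2, THF, −78 °C; then 30, −78 to 0 °C
Reagents that add atoms: none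
Why: Wittig olefination with the preformed semi-stabilised allylic ylide joins the two fragments through a CH=CH unit whose geometry is irrelevant because it is saturated in step 24, and adding the aldehyde to the preformed ylide at −78 °C avoids free amide base in the presence of the ester and the peroxide.

Step 24
Reactants: 32 methyl (2R)-2-[(3S,6S)-6-methyl-6-[(E)-2-[(2S,3S)-3-methyl-3-[2-(2,6,6-trimethylcyclohexa-1,4-dien-1-yl)ethenyl]oxiran-2-yl]ethenyl]-1,2-dioxan-3-yl]propanoate
Product: 33 methyl (2R)-2-[(3S,6R)-6-methyl-6-[2-[(2S,3S)-3-methyl-3-[2-(2,6,6-trimethylcyclohex-1-en-1-yl)ethyl]oxiran-2-yl]ethyl]-1,2-dioxan-3-yl]propanoate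
Conditions: 2-nitrobenzenesulfonohydrazide (excess, in portions), Et3N, CH2Cl2, rt
Reagents that add atoms: none
Why: Diimide reduction (concerted syn transfer of H2 from HN=NH generated in the flask) should saturate the three 1,2-disubstituted alkenes, among them the ring alkene left by the key step, while the tetrasubstituted ring alkene is too hindered to react and the O–O bond, oxirane and ester are inert to diimide; no stereocentre is formed (the dioxane descriptor changes from S to R through the priority rules).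

Step 25
Reactants: 33 methyl (2R)-2-[(3S,6R)-6-methyl-6-[2-[(2S,3S)-3-methyl-3-[2-(2,6,6-trimethylcyclohex-1-en-1-yl)ethyl]oxiran-2-yl]ethyl]-1,2-dioxan-3-yl]propanoate
Product: 34 (2R)-2-[(3S,6R)-6-methyl-6-[2-[(2S,3S)-3-methyl-3-[2-(2,6,6-trimethylcyclohex-1-en-1-yl)ethyl]oxiran-2-yl]ethyl]-1,2-dioxan-3-yl]propanoic acid
Conditions: Me3SnOH, ClCH2CH2Cl, 70 °C; then pH 4 aqueous wash
Reagents that add atoms: water, O
Why: Neutral ester hydrolysis mediated by trimethyltin hydroxide should cleave the methyl ester without enolising the β-peroxy ester or opening the oxirane.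

Compound list
1 | 2-methylpent-4-enal (racemic) | C=CCC(C)C=O | starting material
2 | 3,3,5-trimethylocta-1,7-dien-4-ol (diastereomer mixture) | C=CCC(C)C(O)C(C)(C)C=C | intermediate
3 | 3,3,5-trimethylocta-1,7-dien-4-one (racemic) | C=CCC(C)C(=O)C(C)(C)C=C | intermediate
4 | 2,2,6-trimethylcyclohex-3-en-1-one (racemic) | CC1CC=CC(C)(C)C1=O | intermediate
5 | potassium 2,6,6-trimethylcyclohexa-1,4-dien-1-olate | CC1=C([O-])C(C)(C)C=CC1.[K+] | intermediate
6 | 2,6,6-trimethylcyclohexa-1,4-dien-1-yl trifluoromethanesulfonate | CC1=C(OS(=O)(=O)C(F)(F)F)C(C)(C)C=CC1 | intermediate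
7 | (2,6,6-trimethylcyclohexa-1,4-dien-1-yl)methanol | CC1=C(CO)C(C)(C)C=CC1 | intermediate
8 | [(2,6,6-trimethylcyclohexa-1,4-dien-1-yl)methyl]triphenylphosphonium bromide | CC1=C(C[P+](c2ccccc2)(c2ccccc2)c2ccccc2)C(C)(C)C=CC1.[Br-] | intermediate
9 | ethyl 2-(triphenyl-λ5-phosphanylidene)propanoate | CCOC(=O)C(C)=P(c1ccccc1)(c1ccccc1)c1ccccc1 | starting material
10 | chloroacetaldehyde | ClCC=O | starting material
11 | ethyl (2E)-4-chloro-2-methylbut-2-enoate | CCOC(=O)/C(C)=C/CCl | intermediate
12 | ethyl (2E)-4-(diethoxyphosphoryl)-2-methylbut-2-enoate | CCOC(=O)/C(C)=C/CP(=O)(OCC)OCC | intermediate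
13 | [(2S)-2-methyloxiran-2-yl]methanol | C[C@]1(CO)CO1 | starting material
14 | (2R)-2-methylhex-5-ene-1,2-diol | C=CCC[C@@](C)(O)CO | intermediate
15 | (2R)-2-hydroxy-2-methylhex-5-en-1-yl 4-methylbenzenesulfonate | C=CCC[C@@](C)(O)COS(=O)(=O)c1ccc(C)cc1 | intermediate
16 | (2R)-2-(but-3-en-1-yl)-2-methyloxirane | C=CCC[C@]1(C)CO1 | intermediate
17 | 3-[(2R)-2-methyloxiran-2-yl]propanal | O=CCC[C@]1(C)CO1 | intermediate
18 | (3R,4S)-4-methyl-1-[(2R)-2-methyloxiran-2-yl]hex-5-en-3-ol | C=C[C@H](C)[C@H](O)CC[C@]1(C)CO1 | intermediate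
19 | (3R,4S)-4-methyl-1-[(2R)-2-methyloxiran-2-yl]hex-5-en-3-yl methanesulfonate | C=C[C@H](C)[C@H](OS(C)(=O)=O)CC[C@]1(C)CO1 | intermediate
20 | (2S,5R,6S)-2-hydroperoxy-1-hydroxy-2,6-dimethyloct-7-en-5-yl methanesulfonate | C=C[C@H](C)[C@H](OS(C)(=O)=O)CC[C@](C)(OO)CO | intermediate
21 | [(3S,6S)-6-[(2S)-but-3-en-2-yl]-3-methyl-1,2-dioxan-3-yl]methanol | OC[C@]1(C)CC[C@@H]([C@@H](C)C=C)OO1 | intermediate
22 | (2R)-2-[(3S,6S)-6-(hydroxymethyl)-6-methyl-1,2-dioxan-3-yl]propanal | OC[C@]1(C)CC[C@@H]([C@@H](C)C=O)OO1 | intermediate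
23 | (2R)-2-[(3S,6S)-6-(hydroxymethyl)-6-methyl-1,2-dioxan-3-yl]propanoic acid | OC[C@]1(C)CC[C@@H]([C@@H](C)C(O)=O)OO1 | intermediate
24 | (2R)-2-[(3S,6S)-6-formyl-6-methyl-1,2-dioxan-3-yl]propanoic acid | O=C[C@]1(C)CC[C@@H]([C@@H](C)C(O)=O)OO1 | intermediate
25 | lithium (2E)-1-(diethoxyphosphoryl)-4-ethoxy-3-methyl-4-oxobut-2-en-1-ide | CCOC(=O)/C(C)=C/[CH-]P(=O)(OCC)OCC.[Li+] | intermediate
26 | (2R)-2-[(3S,6S)-6-[(1E,3E)-5-ethoxy-4-methyl-5-oxopenta-1,3-dien-1-yl]-6-methyl-1,2-dioxan-3-yl]propanoic acid | CCOC(=O)/C(C)=C/C=C/[C@]1(C)CC[C@@H]([C@@H](C)C(O)=O)OO1 | intermediate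
27 | (2R)-2-[(3S,6S)-6-[(1E,3E)-5-hydroxy-4-methylpenta-1,3-dien-1-yl]-6-methyl-1,2-dioxan-3-yl]propanoic acid | OC/C(C)=C/C=C/[C@]1(C)CC[C@@H]([C@@H](C)C(O)=O)OO1 | intermediate
28 | methyl (2R)-2-[(3S,6S)-6-[(1E,3E)-5-hydroxy-4-methylpenta-1,3-dien-1-yl]-6-methyl-1,2-dioxan-3-yl]propanoate | OC/C(C)=C/C=C/[C@]1(C)CC[C@@H]([C@@H](C)C(=O)OC)OO1 | intermediate
29 | methyl (2R)-2-[(3S,6S)-6-[(E)-2-[(2S,3S)-3-(hydroxymethyl)-3-methyloxiran-2-yl]ethenyl]-6-methyl-1,2-dioxan-3-yl]propanoate | OC[C@]1(C)O[C@H]1/C=C/[C@]2(C)CC[C@@H]([C@@H](C)C(=O)OC)OO2 | intermediate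
30 | methyl (2R)-2-[(3S,6S)-6-[(E)-2-[(2S,3R)-3-formyl-3-methyloxiran-2-yl]ethenyl]-6-methyl-1,2-dioxan-3-yl]propanoate | O=C[C@]1(C)O[C@H]1/C=C/[C@]2(C)CC[C@@H]([C@@H](C)C(=O)OC)OO2 | intermediate
31 | triphenyl[(2,6,6-trimethylcyclohexa-1,4-dien-1-yl)methylidene]-λ5-phosphane | CC1=C(C=P(c2ccccc2)(c2ccccc2)c2ccccc2)C(C)(C)C=CC1 | intermediate
32 | methyl (2R)-2-[(3S,6S)-6-methyl-6-[(E)-2-[(2S,3S)-3-methyl-3-[2-(2,6,6-trimethylcyclohexa-1,4-dien-1-yl)ethenyl]oxiran-2-yl]ethenyl]-1,2-dioxan-3-yl]propanoate (E/Z mixture at the new alkene) | CC1=C(C=C[C@]2(C)O[C@H]2/C=C/[C@]2(C)CC[C@@H]([C@@H](C)C(=O)OC)OO2)C(C)(C)C=CC1 | intermediate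
33 | methyl (2R)-2-[(3S,6R)-6-methyl-6-[2-[(2S,3S)-3-methyl-3-[2-(2,6,6-trimethylcyclohex-1-en-1-yl)ethyl]oxiran-2-yl]ethyl]-1,2-dioxan-3-yl]propanoate | CC1=C(CC[C@]2(C)O[C@H]2CC[C@]2(C)CC[C@@H]([C@@H](C)C(=O)OC)OO2)C(C)(C)CCC1 | intermediate
34 | (2R)-2-[(3S,6R)-6-methyl-6-[2-[(2S,3S)-3-methyl-3-[2-(2,6,6-trimethylcyclohex-1-en-1-yl)ethyl]oxiran-2-yl]ethyl]-1,2-dioxan-3-yl]propanoic acid | CC1=C(CC[C@]2(C)O[C@H]2CC[C@]2(C)CC[C@@H]([C@@H](C)C(=O)O)OO2)C(C)(C)CCC1 | target

Total step count: 25 (steps 1–6 ring fragment, steps 7–8 phosphonate, steps 9–25 main line).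
Longest linear sequence: 17 steps (13 to 34, steps 9–25).

Steps most likely to fail

Step 15, peroxide ring closure. Base-induced elimination of the mesylate toward the allylic hydrogen, etherification through the neighbouring primary hydroxyl, or fragmentation of the β-hydroxy hydroperoxide may outrun the 6-exo displacement. The fallback sets out from 17 and comes back at 23. Wittig olefination of 17 with methyl 2-(triphenyl-λ5-phosphanylidene)propanoate should give methyl (2E)-2-methyl-5-[(2R)-2-methyloxiran-2-yl]pent-2-enoate F1. The perhydrolysis of step 14 would turn it into methyl (2E,6S)-6-hydroperoxy-7-hydroxy-2,6-dimethylhept-2-enoate F2. Amine-mediated 6-exo conjugate addition of the hydroperoxide to the enoate (Et2NH, CF3CH2OH) would then close the ring to methyl (2R)-2-[(3S,6S)-6-(hydroxymethyl)-6-methyl-1,2-dioxan-3-yl]propanoate F3. In this variant the two new centres rest on substrate control only, so the wanted isomer would have to be separated from its epimers. Hydrolysis with Me3SnOH returns acid 23.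

Step 23, Wittig union. Proton transfer from the ester α-position, attack of the strongly basic hindered ylide at the O–O bond, or deprotonation of the doubly allylic ring CH2 during ylide formation may compete with addition to the hindered aldehyde. The fallback sets out from 7 and comes back at 32. Mitsunobu thioetherification of 7 with 1-phenyl-1H-tetrazole-5-thiol would give 1-phenyl-5-{[(2,6,6-trimethylcyclohexa-1,4-dien-1-yl)methyl]sulfanyl}-1H-tetrazole F4. Oxidation with H2O2 and (NH4)6Mo7O24 would give 1-phenyl-5-{[(2,6,6-trimethylcyclohexa-1,4-dien-1-yl)methyl]sulfonyl}-1H-tetrazole F5. Julia–Kocienski olefination of 30 with the potassium salt of F5 (KN(SiMe3)2, THF, −78 °C), whose carbanion is much less basic than the ylide, should give 32 directly.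

Step 24, triple diimide reduction. Saturation of the hindered ring alkene beside the quaternary carbon may stay incomplete, which would call for large excesses of diimide and leave partly reduced material that is hard to separate. The fallback sets out from 4 and comes back at 33. The ring alkene is removed before any sensitive group exists, by hydrogenation of 4 (H2, Pd/C) to 2,2,6-trimethylcyclohexan-1-one F6. Steps 4 to 6 are then repeated in the saturated series, giving 2,6,6-trimethylcyclohex-1-en-1-yl trifluoromethanesulfonate F7, (2,6,6-trimethylcyclohex-1-en-1-yl)methanol F8 and [(2,6,6-trimethylcyclohex-1-en-1-yl)methyl]triphenylphosphonium bromide F9. Wittig reaction of F9 with 30 would give methyl (2R)-2-[(3S,6S)-6-methyl-6-[(E)-2-[(2S,3S)-3-methyl-3-[2-(2,6,6-trimethylcyclohex-1-en-1-yl)ethenyl]oxiran-2-yl]ethenyl]-1,2-dioxan-3-yl]propanoate F10. Its two remaining unhindered 1,2-disubstituted alkenes should be reduced by diimide under mild conditions to 33.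

Further compounds
F1 | step 15 | methyl (2E)-2-methyl-5-[(2R)-2-methyloxiran-2-yl]pent-2-enoate | COC(=O)/C(C)=C/CC[C@]1(C)CO1
F2 | step 15 | methyl (2E,6S)-6-hydroperoxy-7-hydroxy-2,6-dimethylhept-2-enoate | COC(=O)/C(C)=C/CC[C@](C)(OO)CO
F3 | step 15 | methyl (2R)-2-[(3S,6S)-6-(hydroxymethyl)-6-methyl-1,2-dioxan-3-yl]propanoate | OC[C@]1(C)CC[C@@H]([C@@H](C)C(=O)OC)OO1
F4 | step 23 | 1-phenyl-5-{[(2,6,6-trimethylcyclohexa-1,4-dien-1-yl)methyl]sulfanyl}-1H-tetrazole | CC1=C(CSc2nnnn2-c2ccccc2)C(C)(C)C=CC1
F5 | step 23 | 1-phenyl-5-{[(2,6,6-trimethylcyclohexa-1,4-dien-1-yl)methyl]sulfonyl}-1H-tetrazole | CC1=C(CS(=O)(=O)c2nnnn2-c2ccccc2)C(C)(C)C=CC1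
F6 | step 24 | 2,2,6-trimethylcyclohexan-1-one (racemic) | CC1CCCC(C)(C)C1=O
F7 | step 24 | 2,6,6-trimethylcyclohex-1-en-1-yl trifluoromethanesulfonate | CC1=C(OS(=O)(=O)C(F)(F)F)C(C)(C)CCC1
F8 | step 24 | (2,6,6-trimethylcyclohex-1-en-1-yl)methanol | CC1=C(CO)C(C)(C)CCC1
F9 | step 24 | [(2,6,6-trimethylcyclohex-1-en-1-yl)methyl]triphenylphosphonium bromide | CC1=C(C[P+](c2ccccc2)(c2ccccc2)c2ccccc2)C(C)(C)CCC1.[Br-]
F10 | step 24 | methyl (2R)-2-[(3S,6S)-6-methyl-6-[(E)-2-[(2S,3S)-3-methyl-3-[2-(2,6,6-trimethylcyclohex-1-en-1-yl)ethenyl]oxiran-2-yl]ethenyl]-1,2-dioxan-3-yl]propanoate | CC1=C(C=C[C@]2(C)O[C@H]2/C=C/[C@]2(C)CC[C@@H]([C@@H](C)C(=O)OC)OO2)C(C)(C)CCC1
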